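## Structural features

The target is a 3,6,6-trisubstituted 1,2-dioxane. Numbering from the acid carbon C1, the methine C2 (with its methyl) sits on ring carbon C3, C4 and C5 are ring methylenes, and the fully substituted peroxy carbon C6 carries a methyl group and the chain C7–C8–C9. C9 is joined by a trisubstituted exocyclic alkene to C10 of ring B (C10, C11, C12, C13, C18, C19), which shares the tetrasubstituted C13=C18 alkene with ring A (C13 to C18, gem-dimethyl at C14). C2 and C3 are contiguous stereocentres; C6 lies across the ring from C3 with its chain cis to the C3 branch, and nothing relays stereochemistry between the two sides. A fourth stereochemical element is the Z geometry of C9=C10 (C8 syn to C19): the flanking ring carbons C11 and C19 are both methylenes, so a simple olefination has nothing to choose between. Fragile points are the O–O bond (phosphines, low-valent metals, strong hydride donors, radicals), the C3–H next to the peroxide (base-induced Kornblum–DeLaMare fragmentation), the C2–H once C1 is a carbonyl (β-elimination of the peroxide), and the skipped diene with its doubly allylic C19. The real difficulty is a peroxide of defined configuration at both carbons, above all at quaternary C6, together with the remote alkene geometry. The key step exploits the fact that C6, with its methyl, ring methylene C5 and oxygen, is the tertiary carbinol carbon of (S)-linalool: once that oxygen is tied to C7 as an epoxide, the C6–O bond becomes a leaving group that a C3 hydroperoxide can displace from the rear in a 6-exo closure.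

## Logic of the disconnections

**43 ⇒ 41 ⇒ 40.** No skeletal bond is cut. The C1 carboxyl is traced back to a primary alcohol and then to its silyl ether. C1 stays at the alcohol level throughout because a carbonyl at C1 would make any leaving group or peroxide at C3 prone to β-elimination. The demand is a terminal oxidation that spares the O–O bond and both alkenes.

**40 ⇒ 39.** The C7–C8 single bond is traced back to a C7=C8 alkene. This permits an olefination at C7. The demand is a reduction that takes the disubstituted alkene of a diene and leaves the trisubstituted C9=C10 and the peroxide alone.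

**39 ⇒ 18 + 36.** The C7=C8 bond is cut. C7 is neopentyl and cannot be alkylated, but as an aldehyde on quaternary C6 it is a non-enolisable electrophile. The partner 36 carries both carbocycles and the preformed C9=C10 geometry. The gain is full convergence. The demand is that the carbanion adds to the carbonyl faster than it attacks O–O and that C9=C10 keeps its geometry.

**18 ⇒ 17 ⇒ 16.** After adjusting C7 to the alcohol, the C6–O(peroxide) bond is cut. This opens the dioxane to a C3 hydroperoxide and a C6–C7 epoxide. The gain is that the ring, the C6–O bond and the C6 configuration come from one stereospecific event on an acyclic chain. The demand is attack at C6 (not C7) with clean inversion.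

**16 ⇒ 14 ⇒ 13.** The epoxide is traced back to a silylated O6 next to a C7 sulfonate, and the C3–O(peroxide) bond is cut to a C3 sulfonate of opposite configuration. The order is deliberate. C3 never carries a free hydroxyl while the epoxide exists, and O6 is never free while the C3 sulfonate exists; either pairing would close a tetrahydrofuran. The demand is an SN2 reaction at a β-branched secondary carbon that leaves the neopentyl C7 sulfonate untouched.

**13 ⇒ 12 ⇒ 10.** The C7 oxygen is traced back to the vinyl group by excision of its terminal carbon. The gain is that C6 with its oxygen, methyl and C5 is already in place. The demand is a reductive work-up that does not let the silyl group move from O6 to O7.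

**10 ⇒ 9 ⇒ 8 ⇒ 4 + 5.** The C2–C3 bond is cut (syn-aldol). This sets C2 in its final configuration and C3 in the configuration opposite to the target, ready for inversion. The demand is auxiliary control that overrides the remote C6 centre.

**4 ⇒ 2 ⇒ 1.** The C3=C(isopropylidene) bond is cut. 1 supplies C3 to C7, the C6 methyl and the C6 stereocentre. The demand is cleavage of the trisubstituted alkene in the presence of the vinyl group, with O6 masked so that the aldehyde cannot close to a lactol.

**36 ⇒ 34 ⇒ 32.** The C8–P bond is cut to a primary allylic chloride and then the alcohol. The demand is substitution without allylic transposition.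

**32 ⇒ 30.** The C12–C13 bond of ring B is cut to a vinyl group and an enol triflate. The gain is that the C9=C10 geometry is fixed on an open chain before ring B exists, and the C13=C18 alkene is placed by the triflate. The demand is a 6-membered B-alkyl coupling that tolerates the hydroxyl.

**30 ⇒ 29 ⇒ 27.** The C10–C11 bond is cut (syn-carbometalation of an alkynoate). One event sets the alkene geometry by mechanism: the new carbon and the hydrogen enter cis. The demand is protonation before the adduct can isomerise.

**27 ⇒ 25 ⇒ 24 ⇒ 22 ⇒ 19 + 20.** The C8–C9 bond (acetylide acylation) and the C18–C19 bond (enolate alkylation) are cut, with the enol triflate traced back to the ketone. This reduces the fragment to a ketone that enolises in one direction only and a three-carbon propargyl unit.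

## Other disconnections considered

**Alternative 1:** The cut is the C12–C13 bond of ring B. Forward, the terminal vinyl group of the triflate A2 (ring A enol triflate bearing a 2-ethenylbut-2-enyl chain with a silylated C8 oxygen) would be hydroborated at C12 with 9-BBN-H. The alkylborane would then be coupled with the C13 enol triflate under PdCl2(dppf)/Cs2CO3 to give the bicyclic silyl ether A1.
- In its favour: the C9=C10 geometry is settled on an open chain and carried through by retention at sp2 carbon, the tetrasubstituted alkene is placed unambiguously, and the conditions are mild.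
- Against it here: it creates no stereocentre and leaves the peroxide, C6 and the C2/C3 pair untouched. A synthesis pivoting on it would still have to solve the harder half.
- Comparison: for the carbocycle it is the equal of the chosen plan, which uses the same kind of closure as a supporting step (step 18, on the free alcohol 30). The silyl ether of A2 needs no sacrificial borane for the hydroxyl, a narrow point on which the alternative is better, paid for with one protection and one deprotection. Mechanistically both rest on the same palladium cycle. Step economy is equal for the octalin. The difference is that this closure forms a non-stereogenic bond, whereas the chosen key step forms the bond that carries the most demanding stereocentre.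

**Alternative 2:** The cuts are C3–O and C1–C2. Forward, the tertiary hydroperoxide A4 (C6–OOH, silylated C7 oxygen, (Z)-C2=C3 alkene) would be treated with Pd(OAc)2 and p-benzoquinone under CO in methanol. Anti attack of the peroxide oxygen on the palladium-bound alkene at C3 (6-exo), CO insertion at C2 with retention and methanolysis would give the ester A3.
- In its favour: one step would close the ring, form a C–C bond and set C2 and C3 relative to each other (anti addition to the Z alkene gives the required pair). C1 would arrive at the acid oxidation level, so the auxiliary, the reduction, the C3 inversion and the final oxidation would all be saved. On step economy it is clearly better than the chosen plan.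
- Against it here: hydroperoxides and divalent palladium are uneasy partners (Wacker-type ketone formation through a palladium peroxide, metal-induced O–O decomposition). Oxypalladation–carbonylation is established for alcohols, not for hydroperoxides. The C3/C6 relationship would rest on a chair preference between a methyl and a silyloxymethyl group of similar size. A3 would also need a final ester hydrolysis next to the peroxide.
- Comparison: the chosen plan sets C2, C3 and C6 by three separate stereospecific events and uses no transition metal while the peroxide is built. The alternative is shorter but mechanistically and stereochemically less secure.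

**Alternative 3:** The cuts are C3–O and C6–O together. Forward, sensitised singlet oxygen would add across C3 and C6 of the (E,E)-diene A6 to give the 3,6-cis dihydrodioxine A5, followed by diimide reduction of its ring alkene.
- In its favour: O2 supplies the peroxide directly, both C–O bonds form at once, and the 3,6-cis relationship follows from suprafacial addition to the (E,E)-diene. On that relative relationship it equals the chosen plan. The diene should be reachable in few steps, so step count is equal or slightly better.
- Against it here: the C6 terminus of A6 carries an inward methyl group that disfavours the s-cis conformer, and the allylic hydrogens at the C6 methyl, C7 and C2 invite the Schenck ene reaction. The face of attack would be biased only by the C2 stereocentre, so the absolute sense at C3/C6 is uncertain. A5 also needs selective unmasking of C7 beside C1.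
- Comparison: both plans need a diimide reduction (here on the ring, in the chosen plan on the side chain), so they are equal on that count. The chosen plan takes C6 from the chiral pool by a displacement whose outcome does not depend on facial bias.

Key step: step 10

Assumption: (S)-(+)-linalool (1) is taken to be available in high enantiomeric purity; its tertiary carbon becomes C6.

Remark on descriptors: the C6 carbon is S in 1–16, R in 17, 18 and 39, and S again from 40 on. Only step 10 changes its geometry; the later change is a CIP priority switch. C2 is S in 8, R in 9–41 and S in 42 and 43 for the same reason.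

## Steps

Step 1
Reactants: 1 (S)-linalool
Product: 2 (S)-linalool triethylsilyl ether
Conditions: Et3SiOTf, 2,6-lutidine, CH2Cl2, −78 → 0 °C
Reagents that add atoms: triethylsilyl trifluoromethanesulfonate, CC[Si](CC)(CC)OS(=O)(=O)C(F)(F)F
Why: Silyl triflate/lutidine silylation of a hindered tertiary alcohol; the C–O bond is untouched, so the (S) centre is retained. Masking O6 prevents lactol formation from the aldehyde of step 2 and later keeps O6 from displacing the C3 leaving group.

Step 2
Reactants: 2 (S)-linalool triethylsilyl ether
Product: 4 (4S)-4-methyl-4-(triethylsilyloxy)hex-5-enal, via secondary ozonide 3 (not isolated)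
Conditions: O3 (1.0 equiv; Sudan Red 7B end point), CH2Cl2, −78 °C; then Me2S, −78 °C → rt
Reagents that add atoms: ozone, [O-][O+]=O
Why: Chemoselective ozonolysis: the electron-rich trisubstituted alkene should react far faster than the vinyl group, which is monosubstituted and deactivated by the allylic silyloxy group. Reductive work-up of the ozonide gives the aldehyde and acetone.

Step 3
Reactants: 5 (S)-4-benzyl-3-propanoyl-1,3-oxazolidin-2-one; 4 (4S)-4-methyl-4-(triethylsilyloxy)hex-5-enal
Product: 8 (4S)-4-benzyl-3-[(2S,3R,6S)-3-hydroxy-2,6-dimethyl-6-(triethylsilyloxy)oct-7-enoyl]-1,3-oxazolidin-2-one, via boron enolate 6 (not isolated), via boron aldolate 7 (not isolated)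
Conditions: Bu2BOTf, Et3N, CH2Cl2, 0 °C; then 4, −78 → 0 °C; pH 7 buffer, MeOH, H2O2 (30% aq.), 0 °C
Reagents that add atoms: none
Why: Evans syn-aldol reaction: the (Z)-boron enolate reacts through a closed chair transition state on the face away from the benzyl group, which sets C2 (S) and C3 (R) together under auxiliary control. The remote C6 centre should have no influence.

Step 4
Reactants: 8 syn-aldol adduct
Product: 9 (2R,3R,6S)-2,6-dimethyl-6-(triethylsilyloxy)oct-7-ene-1,3-diol
Conditions: LiBH4, MeOH (1 equiv), THF, 0 °C
Reagents that add atoms: none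
Why: Reductive cleavage of the N-acyl oxazolidinone by hydride attack at the exocyclic carbonyl; the auxiliary is recovered. C1 is taken to the alcohol level so that the later C3 leaving group has no acidifying carbonyl beside it.

Step 5
Reactants: 9 (2R,3R,6S)-2,6-dimethyl-6-(triethylsilyloxy)oct-7-ene-1,3-diol
Product: 10 (2R,3R,6S)-1-(tert-butyldiphenylsilyloxy)-2,6-dimethyl-6-(triethylsilyloxy)oct-7-en-3-ol
Conditions: t-BuPh2SiCl, imidazole, CH2Cl2, 0 °C
Reagents that add atoms: tert-butyl(chloro)diphenylsilane, CC(C)(C)[Si](Cl)(c1ccccc1)c1ccccc1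
Why: Selective silylation of the primary hydroxyl of a 1,3-diol by a bulky silyl chloride. This ether should survive base, buffered HF, peroxide and carbanion chemistry up to step 23.

Step 6
Reactants: 10 (2R,3R,6S)-1-(tert-butyldiphenylsilyloxy)-2,6-dimethyl-6-(triethylsilyloxy)oct-7-en-3-ol
Product: 12 (2S,5R,6R)-7-(tert-butyldiphenylsilyloxy)-2,6-dimethyl-2-(triethylsilyloxy)heptane-1,5-diol, via secondary ozonide 11 (not isolated)
Conditions: O3, CH2Cl2, −78 °C; then NaBH4, MeOH, −78 → 0 °C; AcOH quench
Reagents that add atoms: ozone, [O-][O+]=O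
Why: Ozonolysis of the vinyl group with borohydride work-up excises the terminal carbon and leaves C7 as a primary alcohol on the intact C6 centre. Low temperature and an acidic quench are meant to keep the triethylsilyl group from migrating to the new hydroxyl.

Step 7
Reactants: 12 (2S,5R,6R)-7-(tert-butyldiphenylsilyloxy)-2,6-dimethyl-2-(triethylsilyloxy)heptane-1,5-diol
Product: 13 (2S,5R,6R)-7-(tert-butyldiphenylsilyloxy)-2,6-dimethyl-2-(triethylsilyloxy)heptane-1,5-diyl dimethanesulfonate
Conditions: MeSO2Cl, Et3N, CH2Cl2, 0 °C
Reagents that add atoms: methanesulfonyl chloride, CS(=O)(=O)Cl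
Why: Sulfonylation through sulfene is insensitive to hindrance, so both the secondary C3 and the neopentyl-type C7 hydroxyl are esterified without touching a C–O bond. Placing the C3 leaving group now means no free C3 hydroxyl will ever face the future epoxide.

Step 8
Reactants: 13 bis-mesylate
Product: 14 (2S,5S,6R)-7-(tert-butyldiphenylsilyloxy)-5-hydroperoxy-2,6-dimethyl-2-(triethylsilyloxy)heptyl methanesulfonate
Conditions: H2O2 (50% aq., excess), KOH, MeOH/THF, 0 °C → rt
Reagents that add atoms: hydrogen peroxide, OO
Why: SN2 displacement of a secondary mesylate by hydroperoxide anion, a weakly basic alpha-effect nucleophile, should invert C3 (R to S). The C7 mesylate sits on a neopentyl carbon without beta-hydrogens and is inert to intermolecular attack, and the silylated O6 cannot cyclise onto C3.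

Step 9
Reactants: 14 hydroperoxy mesylate
Product: 16 tert-butyl{[(2R,3S)-3-hydroperoxy-2-methyl-5-[(2S)-2-methyloxiran-2-yl]pentyl]oxy}diphenylsilane, via hydroxy mesylate 15 (not isolated)
Conditions: HF·pyridine, pyridine, THF, 0 °C → rt; then K2CO3, MeOH, 0 °C
Reagents that add atoms: none
Why: Buffered HF should remove the triethylsilyl group much faster than the primary tert-butyldiphenylsilyl group; carbonate then closes the epoxide by 3-exo-tet displacement of the adjacent mesylate, with retention at C6 because its C–O bond is not broken. Under base the peroxy anion has only a tertiary carbon or a seven-membered closure at C7 open to it, both slow at 0 °C.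

Step 10
Reactants: 16 hydroperoxy epoxide
Product: 17 [(3R,6S)-6-[(2R)-1-(tert-butyldiphenylsilyloxy)propan-2-yl]-3-methyl-1,2-dioxan-3-yl]methanol
Conditions: (1S)-(+)-10-camphorsulfonic acid (0.1 equiv), CH2Cl2, 0 °C
Reagents that add atoms: none
Why: The sulfonic acid hydrogen-bonds to (or protonates) the epoxide oxygen, and the terminal oxygen of the C3 hydroperoxide attacks C6 from the face opposite the C6–O bond as that bond breaks, so the former ring oxygen becomes the C7 hydroxyl. The closest known reaction type is the acid-promoted intramolecular opening of epoxides and oxetanes by hydroperoxides to 1,2-dioxanes and 1,2-dioxolanes, the peroxide counterpart of the epoxy-alcohol route to cyclic ethers. The one ring formed, the 1,2-dioxane, closes in the 6-exo-tet mode (O–O–C3–C4–C5–C6, epoxide oxygen outside the new ring). The one new stereocentre, C6, is controlled by the substrate alone: the (S)-epoxide carbon inherited from 1 is inverted, giving the (R)-configured peroxy carbon of 17 with C7 cis to the C3 branch, while C2 and C3 are spectators. The step needs regioselectivity for C6 over C7, which the substrate secures twice: positive charge builds up better at the tertiary carbon, and a six-membered exo closure beats a seven-membered endo one. It needs stereochemical fidelity, meaning a tight rear-side displacement and no free tertiary cation, which a catalytic weak-counter-ion acid in a non-ionising solvent at 0 °C and the proximity of the internal nucleophile should favour. It also needs chemoselectivity against a hydride shift to an aldehyde and against intermolecular opening, which the absence of a strong Lewis acid and of external nucleophiles, together with moderate dilution, should provide.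

Step 11
Reactants: 17 dioxane alcohol
Product: 18 (3R,6S)-6-[(2R)-1-(tert-butyldiphenylsilyloxy)propan-2-yl]-3-methyl-1,2-dioxane-3-carbaldehyde
Conditions: Dess–Martin periodinane, NaHCO3, CH2Cl2, 0 °C → rt
Reagents that add atoms: none
Why: Dess–Martin oxidation under buffered, non-basic conditions. The aldehyde has no alpha-hydrogen (C6 is quaternary), so neither epimerisation nor elimination of the peroxide can occur, and the periodinane does not attack the O–O bond.

Step 12
Reactants: 19 2,2-dimethylcyclohexan-1-one; 20 3-bromo-1-(trimethylsilyl)prop-1-yne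
Product: 22 2,2-dimethyl-6-[3-(trimethylsilyl)prop-2-yn-1-yl]cyclohexan-1-one (racemic), via lithium enolate 21 (not isolated)
Conditions: LiN(iPr)2, THF, −78 °C; then 20, DMPU, −78 → 0 °C
Reagents that add atoms: none
Why: Enolate alkylation: the ketone can enolise only toward C6 because C2 is quaternary, and the propargylic bromide is a reactive SN2 partner whose silyl cap removes the acidic alkyne proton. The new centre is racemic and disappears in step 13.

Step 13
Reactants: 22 propargylated ketone
Product: 24 6,6-dimethyl-2-[3-(trimethylsilyl)prop-2-yn-1-yl]cyclohex-1-en-1-yl trifluoromethanesulfonate, via potassium enolate 23 (not isolated)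
Conditions: KN(SiMe3)2, THF, −78 → 0 °C; then PhNTf2, −78 °C → rt
Reagents that add atoms: N-phenylbis(trifluoromethanesulfonimide), O=S(=O)(N(c1ccccc1)S(=O)(=O)C(F)(F)F)C(F)(F)F
Why: O-sulfonylation of the only possible enolate fixes the position of the future tetrasubstituted C13=C18 alkene without ambiguity.

Step 14
Reactants: 24 silylalkyne enol triflate
Product: 25 6,6-dimethyl-2-(prop-2-yn-1-yl)cyclohex-1-en-1-yl trifluoromethanesulfonate
Conditions: K2CO3 (cat.), MeOH, 0 °C
Reagents that add atoms: none
Why: Methanolysis of the alkynyl–silicon bond; brief treatment at 0 °C should leave the hindered enol triflate alone.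

Step 15
Reactants: 25 terminal alkyne
Product: 27 methyl 4-[3,3-dimethyl-2-(trifluoromethanesulfonyloxy)cyclohex-1-en-1-yl]but-2-ynoate, via lithium acetylide 26 (not isolated)
Conditions: LiN(iPr)2 (1.05 equiv), THF, −78 °C; then ClCO2Me, −78 → −20 °C
Reagents that add atoms: methyl chloroformate, COC(=O)Cl
Why: Acylation of a lithium acetylide introduces C8. The amide base is used instead of an alkyllithium because it does not attack the sulfonyl group of the enol triflate at −78 °C.

Step 16
Reactants: 27 alkynoate
Product: 29 methyl (2E)-3-{[3,3-dimethyl-2-(trifluoromethanesulfonyloxy)cyclohex-1-en-1-yl]methyl}penta-2,4-dienoate, via alkenylcopper adduct 28 (not isolated)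
Conditions: CH2=CHMgBr (2.2 equiv), CuBr·SMe2 (1.1 equiv), THF, −78 °C; then 27, −78 °C; MeOH, −78 °C
Reagents that add atoms: vinylmagnesium bromide, C=C[Mg]Br
Why: Conjugate syn-carbocupration of an alkynoate: the vinyl group (C11–C12) and copper add to the same side, and protonation at −78 °C with retention places hydrogen cis to the vinyl group, hence C8 cis to C19, the Z relationship of the target. The enol triflate should not couple with the cuprate at this temperature.

Step 17
Reactants: 29 dienoate
Product: 30 2-[(2E)-2-ethenyl-4-hydroxybut-2-en-1-yl]-6,6-dimethylcyclohex-1-en-1-yl trifluoromethanesulfonate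
Conditions: iBu2AlH (2.5 equiv), CH2Cl2, −78 °C; aq. potassium sodium tartrate
Reagents that add atoms: none
Why: 1,2-Reduction of the conjugated ester to the allylic alcohol. Removing the carbonyl ends the risk of base-mediated isomerisation of C9=C10 through a dienolate.

Step 18
Reactants: 30 dienol triflate
Product: 32 2-[(2Z)-5,5-dimethyl-3,4,5,6,7,8-hexahydronaphthalen-2(1H)-ylidene]ethan-1-ol, via bis-borylated intermediate 31 (not isolated)
Conditions: 9-BBN-H (2.5 equiv), THF, 0 °C → rt; then PdCl2(dppf) (10 mol%), Cs2CO3, DMF/THF/H2O, high dilution, rt → 50 °C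
Reagents that add atoms: none
Why: Anti-Markovnikov hydroboration of the terminal vinyl group (the hydroxyl is tied up as a borinate by the first equivalent) followed by intramolecular B-alkyl Suzuki–Miyaura coupling with the enol triflate closes ring B at C12–C13. Both sp2 carbons react with retention, so the C9=C10 geometry is carried over and the C13=C18 alkene forms where the triflate stood.

Step 19
Reactants: 32 bicyclic allylic alcohol
Product: 34 (2Z)-2-(2-chloroethylidene)-5,5-dimethyl-1,2,3,4,5,6,7,8-octahydronaphthalene, via allylic mesylate 33 (not isolated)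
Conditions: MeSO2Cl, 2,4,6-collidine, LiCl, DMF, 0 °C
Reagents that add atoms: lithium chloride, [Li+].[Cl-]
Why: Activation and direct SN2 chloride displacement at the primary allylic carbon. Attack at the fully substituted C10 is blocked, so no transposition or loss of geometry is expected.

Step 20
Reactants: 34 allylic chloride
Product: 36 {2-[(2Z)-5,5-dimethyl-3,4,5,6,7,8-hexahydronaphthalen-2(1H)-ylidene]ethyl}(diphenyl)phosphine oxide, via allylic phosphine 35 (not isolated)
Conditions: Ph2PH, n-BuLi, THF, −78 °C; then 34, −78 → 0 °C; then H2O2 (30% aq.), CH2Cl2, 0 °C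
Reagents that add atoms: diphenylphosphine (as its lithium salt), c1ccc(cc1)Pc1ccccc1; hydrogen peroxide, OO
Why: SN2 alkylation of lithium diphenylphosphide at the primary allylic chloride, then oxidation at phosphorus. Uncatalysed H2O2 should not touch the alkenes.

Step 21
Reactants: 36 allylic phosphine oxide; 18 dioxane aldehyde
Product: 39 tert-butyl{(2R)-2-[(3S,6R)-6-{(1E)-3-[(2Z)-5,5-dimethyl-3,4,5,6,7,8-hexahydronaphthalen-2(1H)-ylidene]prop-1-en-1-yl}-6-methyl-1,2-dioxan-3-yl]propoxy}diphenylsilane, via lithiated phosphine oxide 37 (not isolated), via lithium oxido adduct 38 (not isolated)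
Conditions: n-BuLi, THF, −78 °C; then 18, −78 °C → rt
Reagents that add atoms: none
Why: Horner–Wittig olefination: the allylic anion adds through its alpha carbon (the gamma carbon C10 is fully substituted) to the non-enolisable aldehyde, and the adduct, whose elimination gives a conjugated diene, should lose lithium diphenylphosphinate on warming to give mainly the (E)-C7=C8 alkene. The C9=C10 geometry is expected to persist, as is usual for allylic phosphine oxide anions.

Step 22
Reactants: 39 diene
Product: 40 tert-butyl{(2R)-2-[(3S,6S)-6-{3-[(2Z)-5,5-dimethyl-3,4,5,6,7,8-hexahydronaphthalen-2(1H)-ylidene]propyl}-6-methyl-1,2-dioxan-3-yl]propoxy}diphenylsilane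
Conditions: KO2C–N=N–CO2K, AcOH, MeOH/CH2Cl2, 0 °C → rt (portionwise)
Reagents that add atoms: none
Why: Diimide reduction: two hydrogens are transferred in a concerted syn fashion without cleaving O–O bonds. Its rate falls steeply with alkene substitution, so the disubstituted C7=C8 bond should be reduced ahead of the trisubstituted C9=C10 and tetrasubstituted C13=C18 bonds.

Step 23
Reactants: 40 silyl ether
Product: 41 (2R)-2-[(3S,6S)-6-{3-[(2Z)-5,5-dimethyl-3,4,5,6,7,8-hexahydronaphthalen-2(1H)-ylidene]propyl}-6-methyl-1,2-dioxan-3-yl]propan-1-ol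
Conditions: Bu4NF, AcOH, THF, 0 °C → rt
Reagents that add atoms: none
Why: Fluoride cleavage of the silyl ether. Buffering with acetic acid keeps the medium from becoming basic enough for Kornblum–DeLaMare fragmentation at C3.

Step 24
Reactants: 41 primary alcohol
Product: 43 (2S)-2-[(3S,6S)-6-{3-[(2Z)-5,5-dimethyl-3,4,5,6,7,8-hexahydronaphthalen-2(1H)-ylidene]propyl}-6-methyl-1,2-dioxan-3-yl]propanoic acid, via aldehyde 42 (not isolated)
Conditions: TEMPO (cat.), PhI(OAc)2, MeCN/H2O, 0 °C → rt
Reagents that add atoms: water, O
Why: Oxoammonium-mediated oxidation of the primary alcohol to the aldehyde and, through its hydrate, to the acid in one flask. The mildly acidic medium should avoid both epimerisation at C2 and beta-elimination of the peroxide, and the system does not oxidise the alkenes or the O–O bond.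

## Compound list

1 | (S)-linalool, (3S)-3,7-dimethylocta-1,6-dien-3-ol | CC(C)=CCC[C@@](O)(C)C=C | starting material
2 | triethyl{[(3S)-3,7-dimethylocta-1,6-dien-3-yl]oxy}silane | CC(C)=CCC[C@@](O[Si](CC)(CC)CC)(C)C=C | intermediate
3 | 3,3-dimethyl-5-[(3S)-3-methyl-3-(triethylsilyloxy)pent-4-en-1-yl]-1,2,4-trioxolane (mixture at C5) | CC1(C)OOC(CC[C@@](O[Si](CC)(CC)CC)(C)C=C)O1 | intermediate (not isolated)
4 | (4S)-4-methyl-4-(triethylsilyloxy)hex-5-enal | O=CCC[C@@](O[Si](CC)(CC)CC)(C)C=C | intermediate
5 | (S)-4-benzyl-3-propanoyl-1,3-oxazolidin-2-one | CCC(=O)N1[C@@H](Cc2ccccc2)COC1=O | starting material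
6 | (Z)-dibutylboron enolate of 5 | C/C=C(\OB(CCCC)CCCC)N1[C@@H](Cc2ccccc2)COC1=O | intermediate (not isolated)
7 | dibutylboron aldolate of 8 | C[C@H](C(=O)N1[C@@H](Cc2ccccc2)COC1=O)[C@H](OB(CCCC)CCCC)CC[C@@](O[Si](CC)(CC)CC)(C)C=C | intermediate (not isolated)
8 | (4S)-4-benzyl-3-[(2S,3R,6S)-3-hydroxy-2,6-dimethyl-6-(triethylsilyloxy)oct-7-enoyl]-1,3-oxazolidin-2-one | C[C@H](C(=O)N1[C@@H](Cc2ccccc2)COC1=O)[C@H](O)CC[C@@](O[Si](CC)(CC)CC)(C)C=C | intermediate
9 | (2R,3R,6S)-2,6-dimethyl-6-(triethylsilyloxy)oct-7-ene-1,3-diol | C[C@H](CO)[C@H](O)CC[C@@](O[Si](CC)(CC)CC)(C)C=C | intermediate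
10 | (2R,3R,6S)-1-(tert-butyldiphenylsilyloxy)-2,6-dimethyl-6-(triethylsilyloxy)oct-7-en-3-ol | C[C@H](CO[Si](c1ccccc1)(c1ccccc1)C(C)(C)C)[C@H](O)CC[C@@](O[Si](CC)(CC)CC)(C)C=C | intermediate
11 | secondary ozonide (1,2,4-trioxolan-3-yl in place of the vinyl group of 10; mixture at the ozonide carbon) | C[C@H](CO[Si](c1ccccc1)(c1ccccc1)C(C)(C)C)[C@H](O)CC[C@@](O[Si](CC)(CC)CC)(C)C1OOCO1 | intermediate (not isolated)
12 | (2S,5R,6R)-7-(tert-butyldiphenylsilyloxy)-2,6-dimethyl-2-(triethylsilyloxy)heptane-1,5-diol | C[C@H](CO[Si](c1ccccc1)(c1ccccc1)C(C)(C)C)[C@H](O)CC[C@@](O[Si](CC)(CC)CC)(C)CO | intermediate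
13 | (2S,5R,6R)-7-(tert-butyldiphenylsilyloxy)-2,6-dimethyl-2-(triethylsilyloxy)heptane-1,5-diyl dimethanesulfonate | C[C@H](CO[Si](c1ccccc1)(c1ccccc1)C(C)(C)C)[C@H](OS(C)(=O)=O)CC[C@@](O[Si](CC)(CC)CC)(C)COS(C)(=O)=O | intermediate
14 | (2S,5S,6R)-7-(tert-butyldiphenylsilyloxy)-5-hydroperoxy-2,6-dimethyl-2-(triethylsilyloxy)heptyl methanesulfonate | C[C@H](CO[Si](c1ccccc1)(c1ccccc1)C(C)(C)C)[C@@H](OO)CC[C@@](O[Si](CC)(CC)CC)(C)COS(C)(=O)=O | intermediate
15 | (2S,5S,6R)-7-(tert-butyldiphenylsilyloxy)-5-hydroperoxy-2-hydroxy-2,6-dimethylheptyl methanesulfonate | C[C@H](CO[Si](c1ccccc1)(c1ccccc1)C(C)(C)C)[C@@H](OO)CC[C@@](O)(C)COS(C)(=O)=O | intermediate (not isolated)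
16 | tert-butyl{[(2R,3S)-3-hydroperoxy-2-methyl-5-[(2S)-2-methyloxiran-2-yl]pentyl]oxy}diphenylsilane | C[C@H](CO[Si](c1ccccc1)(c1ccccc1)C(C)(C)C)[C@@H](OO)CC[C@@]1(C)CO1 | intermediate (key-step precursor)
17 | [(3R,6S)-6-[(2R)-1-(tert-butyldiphenylsilyloxy)propan-2-yl]-3-methyl-1,2-dioxan-3-yl]methanol | C[C@H](CO[Si](c1ccccc1)(c1ccccc1)C(C)(C)C)[C@@H]1CC[C@](C)(CO)OO1 | intermediate (key-step product)
18 | (3R,6S)-6-[(2R)-1-(tert-butyldiphenylsilyloxy)propan-2-yl]-3-methyl-1,2-dioxane-3-carbaldehyde | C[C@H](CO[Si](c1ccccc1)(c1ccccc1)C(C)(C)C)[C@@H]1CC[C@](C)(C=O)OO1 | intermediate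
19 | 2,2-dimethylcyclohexan-1-one | CC1(C)CCCCC1=O | starting material
20 | 3-bromo-1-(trimethylsilyl)prop-1-yne | C[Si](C)(C)C#CCBr | starting material
21 | lithium 6,6-dimethylcyclohex-1-en-1-olate | [Li+].[O-]C1=CCCCC1(C)C | intermediate (not isolated)
22 | 2,2-dimethyl-6-[3-(trimethylsilyl)prop-2-yn-1-yl]cyclohexan-1-one (racemic) | CC1(C)CCCC(CC#C[Si](C)(C)C)C1=O | intermediate
23 | potassium 6,6-dimethyl-2-[3-(trimethylsilyl)prop-2-yn-1-yl]cyclohex-1-en-1-olate | [K+].[O-]C1=C(CC#C[Si](C)(C)C)CCCC1(C)C | intermediate (not isolated)
24 | 6,6-dimethyl-2-[3-(trimethylsilyl)prop-2-yn-1-yl]cyclohex-1-en-1-yl trifluoromethanesulfonate | CC1(C)CCCC(CC#C[Si](C)(C)C)=C1OS(=O)(=O)C(F)(F)F | intermediate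
25 | 6,6-dimethyl-2-(prop-2-yn-1-yl)cyclohex-1-en-1-yl trifluoromethanesulfonate | CC1(C)CCCC(CC#C)=C1OS(=O)(=O)C(F)(F)F | intermediate
26 | lithium acetylide of 25 | [Li+].[C-]#CCC1=C(OS(=O)(=O)C(F)(F)F)C(C)(C)CCC1 | intermediate (not isolated)
27 | methyl 4-[3,3-dimethyl-2-(trifluoromethanesulfonyloxy)cyclohex-1-en-1-yl]but-2-ynoate | COC(=O)C#CCC1=C(OS(=O)(=O)C(F)(F)F)C(C)(C)CCC1 | intermediate
28 | alkenylcopper adduct (copper at C9, cis to the new vinyl group) | COC(=O)/C([Cu])=C(/C=C)CC1=C(OS(=O)(=O)C(F)(F)F)C(C)(C)CCC1 | intermediate (not isolated)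
29 | methyl (2E)-3-{[3,3-dimethyl-2-(trifluoromethanesulfonyloxy)cyclohex-1-en-1-yl]methyl}penta-2,4-dienoate | COC(=O)/C=C(/C=C)CC1=C(OS(=O)(=O)C(F)(F)F)C(C)(C)CCC1 | intermediate
30 | 2-[(2E)-2-ethenyl-4-hydroxybut-2-en-1-yl]-6,6-dimethylcyclohex-1-en-1-yl trifluoromethanesulfonate | OC/C=C(/C=C)CC1=C(OS(=O)(=O)C(F)(F)F)C(C)(C)CCC1 | intermediate
31 | bis-borylated intermediate (O-borinate at C8, B-alkyl-9-BBN at C12) | B1(OC/C=C(/CCB2C3CCCC2CCC3)CC2=C(OS(=O)(=O)C(F)(F)F)C(C)(C)CCC2)C2CCCC1CCC2 | intermediate (not isolated)
32 | 2-[(2Z)-5,5-dimethyl-3,4,5,6,7,8-hexahydronaphthalen-2(1H)-ylidene]ethan-1-ol | OC/C=C1/CCC2=C(CCCC2(C)C)C1 | intermediate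
33 | 2-[(2Z)-5,5-dimethyl-3,4,5,6,7,8-hexahydronaphthalen-2(1H)-ylidene]ethyl methanesulfonate | CS(=O)(=O)OC/C=C1/CCC2=C(CCCC2(C)C)C1 | intermediate (not isolated)
34 | (2Z)-2-(2-chloroethylidene)-5,5-dimethyl-1,2,3,4,5,6,7,8-octahydronaphthalene | ClC/C=C1/CCC2=C(CCCC2(C)C)C1 | intermediate
35 | {2-[(2Z)-5,5-dimethyl-3,4,5,6,7,8-hexahydronaphthalen-2(1H)-ylidene]ethyl}diphenylphosphane | c1ccccc1P(C/C=C1/CCC2=C(CCCC2(C)C)C1)c1ccccc1 | intermediate (not isolated)
36 | {2-[(2Z)-5,5-dimethyl-3,4,5,6,7,8-hexahydronaphthalen-2(1H)-ylidene]ethyl}(diphenyl)phosphine oxide | O=P(C/C=C1/CCC2=C(CCCC2(C)C)C1)(c1ccccc1)c1ccccc1 | intermediate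
37 | lithiated 36 (carbanion at C8) | [Li+].O=P([CH-]/C=C1/CCC2=C(CCCC2(C)C)C1)(c1ccccc1)c1ccccc1 | intermediate (not isolated)
38 | lithium oxido adduct of 37 and 18 (C7–O⁻, C8–P; mixture at C7 and C8) | [Li+].C[C@H](CO[Si](c1ccccc1)(c1ccccc1)C(C)(C)C)[C@@H]1CC[C@](C)(C([O-])C(/C=C2/CCC3=C(CCCC3(C)C)C2)P(=O)(c2ccccc2)c2ccccc2)OO1 | intermediate (not isolated)
39 | tert-butyl{(2R)-2-[(3S,6R)-6-{(1E)-3-[(2Z)-5,5-dimethyl-3,4,5,6,7,8-hexahydronaphthalen-2(1H)-ylidene]prop-1-en-1-yl}-6-methyl-1,2-dioxan-3-yl]propoxy}diphenylsilane | C[C@H](CO[Si](c1ccccc1)(c1ccccc1)C(C)(C)C)[C@@H]1CC[C@](C)(/C=C/C=C2/CCC3=C(CCCC3(C)C)C2)OO1 | intermediate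
40 | tert-butyl{(2R)-2-[(3S,6S)-6-{3-[(2Z)-5,5-dimethyl-3,4,5,6,7,8-hexahydronaphthalen-2(1H)-ylidene]propyl}-6-methyl-1,2-dioxan-3-yl]propoxy}diphenylsilane | C[C@H](CO[Si](c1ccccc1)(c1ccccc1)C(C)(C)C)[C@@H]1CC[C@](C)(CC/C=C2/CCC3=C(CCCC3(C)C)C2)OO1 | intermediate
41 | (2R)-2-[(3S,6S)-6-{3-[(2Z)-5,5-dimethyl-3,4,5,6,7,8-hexahydronaphthalen-2(1H)-ylidene]propyl}-6-methyl-1,2-dioxan-3-yl]propan-1-ol | C[C@H](CO)[C@@H]1CC[C@](C)(CC/C=C2/CCC3=C(CCCC3(C)C)C2)OO1 | intermediate
42 | (2S)-2-[(3S,6S)-6-{3-[(2Z)-5,5-dimethyl-3,4,5,6,7,8-hexahydronaphthalen-2(1H)-ylidene]propyl}-6-methyl-1,2-dioxan-3-yl]propanal | C[C@H](C=O)[C@@H]1CC[C@](C)(CC/C=C2/CCC3=C(CCCC3(C)C)C2)OO1 | intermediate (not isolated)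
43 | (2S)-2-[(3S,6S)-6-{3-[(2Z)-5,5-dimethyl-3,4,5,6,7,8-hexahydronaphthalen-2(1H)-ylidene]propyl}-6-methyl-1,2-dioxan-3-yl]propanoic acid | C[C@H](C(=O)O)[C@@H]1CC[C@](C)(CC/C=C2/CCC3=C(CCCC3(C)C)C2)OO1 | target

## Step count and least certain steps

Total: 24 steps. Longest linear sequence: 15 steps (1 to 43 through steps 1–11 and 21–24). The octalin branch takes 9 steps (12–20) before the union in step 21.

**Step 10 (key step).** The most likely failure is partial ionisation at C6 before the peroxide oxygen arrives, which would erode the stereochemical fidelity, or a hydride shift that turns the epoxide into an aldehyde; attack at C7 is the lesser risk. Fallback, which reverses the roles of the two peroxide carbons: starting from 13, the silyl group is removed and the epoxide closed as in step 9 to give the epoxy mesylate (2R,3R)-1-(tert-butyldiphenylsilyloxy)-2-methyl-5-[(2S)-2-methyloxiran-2-yl]pentan-3-yl methanesulfonate F1. Ethereal H2O2 with catalytic H3PMo12O40 then opens the epoxide intermolecularly at the tertiary carbon with inversion to give the tertiary hydroperoxide (2R,3R,6R)-1-(tert-butyldiphenylsilyloxy)-6-hydroperoxy-7-hydroxy-2,6-dimethylheptan-3-yl methanesulfonate F2. KOtBu with 18-crown-6 in THF at 0 °C then closes the ring by intramolecular SN2 displacement of the C3 mesylate with inversion. Both centres end as in the main route, and the sequence rejoins it at 17.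

**Step 8.** The displacement takes place at a β-branched secondary carbon and may be slow, so that elimination toward C2 or C4, attack by methoxide or hydroxide, and gradual loss of the triethylsilyl group compete. Fallback, using a protected and less basic peroxide nucleophile: 13 is treated with 2-methoxypropan-2-yl hydroperoxide (made by ozonolysis of 2,3-dimethylbut-2-ene in methanol) and CsOH·H2O in DMF. This gives the peroxyketal (2S,5S,6R)-7-(tert-butyldiphenylsilyloxy)-5-[(2-methoxypropan-2-yl)peroxy]-2,6-dimethyl-2-(triethylsilyloxy)heptyl methanesulfonate F3 with inversion at C3. Brief treatment with AcOH/H2O/THF releases the hydroperoxide, rejoining the route at 14.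

**Step 22.** Over-reduction into the C9=C10 bond or incomplete conversion is the likely problem. The C7=C8 bond is disubstituted but shielded by the quaternary C6, which narrows the rate gap to the trisubstituted alkene. Fallback, changing from reagent transfer to catalyst control: 39 is hydrogenated with RhCl(PPh3)3 under H2 (1 atm) in benzene/ethanol, a catalyst whose rate drops very sharply beyond disubstituted alkenes and which should not insert into a dialkyl peroxide. It leads directly to 40 (no new compound, F0).

**Step 21.** The lithiated phosphine oxide is a strong base and nucleophile. Attack on the O–O bond, deprotonation at C3 with fragmentation, or slow addition to the hindered aldehyde followed by incomplete elimination of the phosphinate could each lower the yield. Fallback, using a neutral-collapse olefination: 34 is heated with PPh3 in MeCN to give {2-[(2Z)-5,5-dimethyl-3,4,5,6,7,8-hexahydronaphthalen-2(1H)-ylidene]ethyl}triphenylphosphonium chloride F4. Its ylide (NaN(SiMe3)2, THF, −78 °C) is combined with 18 in a Wittig reaction, which should give 39 together with its (7Z)-isomer, the (1Z)-prop-1-enyl diene F5. Both are reduced in step 22 to the same compound, so the route is rejoined at 40.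

**Step 2.** Loss of chemoselectivity, with ozone also cleaving the vinyl group, would destroy the C7 handle. Fallback, replacing ozone by a two-stage oxidative cleavage: 2 is epoxidised with mCPBA (1.0 equiv, CH2Cl2, 0 °C), which strongly prefers the trisubstituted alkene, to give triethyl{[(3S)-5-(3,3-dimethyloxiran-2-yl)-3-methylpent-1-en-3-yl]oxy}silane F6. This is cleaved with H5IO6 in THF/Et2O to the aldehyde, rejoining the route at 4.

## Further compounds

F1 | step 10 | (2R,3R)-1-(tert-butyldiphenylsilyloxy)-2-methyl-5-[(2S)-2-methyloxiran-2-yl]pentan-3-yl methanesulfonate | C[C@H](CO[Si](c1ccccc1)(c1ccccc1)C(C)(C)C)[C@H](OS(C)(=O)=O)CC[C@@]1(C)CO1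
F2 | step 10 | (2R,3R,6R)-1-(tert-butyldiphenylsilyloxy)-6-hydroperoxy-7-hydroxy-2,6-dimethylheptan-3-yl methanesulfonate | C[C@H](CO[Si](c1ccccc1)(c1ccccc1)C(C)(C)C)[C@H](OS(C)(=O)=O)CC[C@](C)(CO)OO
F3 | step 8 | (2S,5S,6R)-7-(tert-butyldiphenylsilyloxy)-5-[(2-methoxypropan-2-yl)peroxy]-2,6-dimethyl-2-(triethylsilyloxy)heptyl methanesulfonate | C[C@H](CO[Si](c1ccccc1)(c1ccccc1)C(C)(C)C)[C@@H](OOC(C)(C)OC)CC[C@@](O[Si](CC)(CC)CC)(C)COS(C)(=O)=O
F0 | step 22 | none | none
F4 | step 21 | {2-[(2Z)-5,5-dimethyl-3,4,5,6,7,8-hexahydronaphthalen-2(1H)-ylidene]ethyl}triphenylphosphonium chloride | [Cl-].C(/C=C1/CCC2=C(CCCC2(C)C)C1)[P+](c1ccccc1)(c1ccccc1)c1ccccc1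
F5 | step 21 | tert-butyl{(2R)-2-[(3S,6R)-6-{(1Z)-3-[(2Z)-5,5-dimethyl-3,4,5,6,7,8-hexahydronaphthalen-2(1H)-ylidene]prop-1-en-1-yl}-6-methyl-1,2-dioxan-3-yl]propoxy}diphenylsilane | C[C@H](CO[Si](c1ccccc1)(c1ccccc1)C(C)(C)C)[C@@H]1CC[C@](C)(/C=C\C=C2\CCC3=C(CCCC3(C)C)C2)OO1
F6 | step 2 | triethyl{[(3S)-5-(3,3-dimethyloxiran-2-yl)-3-methylpent-1-en-3-yl]oxy}silane (mixture at the oxirane carbon) | CC1(C)OC1CC[C@@](O[Si](CC)(CC)CC)(C)C=C
A1 | alternative 1 | tert-butyl{2-[(2Z)-5,5-dimethyl-3,4,5,6,7,8-hexahydronaphthalen-2(1H)-ylidene]ethoxy}dimethylsilane | CC(C)(C)[Si](C)(C)OC/C=C1/CCC2=C(CCCC2(C)C)C1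
A2 | alternative 1 | 2-[(2E)-4-(tert-butyldimethylsilyloxy)-2-ethenylbut-2-en-1-yl]-6,6-dimethylcyclohex-1-en-1-yl trifluoromethanesulfonate | CC(C)(C)[Si](C)(C)OC/C=C(/C=C)CC1=C(OS(=O)(=O)C(F)(F)F)C(C)(C)CCC1
A3 | alternative 2 | methyl (2S)-2-[(3S,6R)-6-{[(tert-butyldimethylsilyl)oxy]methyl}-6-methyl-1,2-dioxan-3-yl]propanoate | C[C@H](C(=O)OC)[C@@H]1CC[C@](C)(CO[Si](C)(C)C(C)(C)C)OO1
A4 | alternative 2 | tert-butyl{[(2R,5Z)-2-hydroperoxy-2-methylhept-5-en-1-yl]oxy}dimethylsilane | C/C=C\CC[C@](C)(CO[Si](C)(C)C(C)(C)C)OO
A5 | alternative 3 | tert-butyl{[(3R,6S)-6-[(2R)-1-(tert-butyldiphenylsilyloxy)propan-2-yl]-3-methyl-3,6-dihydro-1,2-dioxin-3-yl]methoxy}dimethylsilane | C[C@H](CO[Si](c1ccccc1)(c1ccccc1)C(C)(C)C)[C@@H]1C=C[C@](C)(CO[Si](C)(C)C(C)(C)C)OO1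
A6 | alternative 3 | tert-butyl{[(2E,4E,6S)-7-(tert-butyldiphenylsilyloxy)-2,6-dimethylhepta-2,4-dien-1-yl]oxy}dimethylsilane | C[C@H](CO[Si](c1ccccc1)(c1ccccc1)C(C)(C)C)/C=C/C=C(\C)CO[Si](C)(C)C(C)(C)C
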